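## Structural features

Gibberellane numbering (C1–C19, C20 absent) is used throughout; the target has a cyclohexane ring A (C1–C5, C10), a cyclopentane ring B (C5, C6, C8, C9, C10) and a bicyclo[3.2.1]octane C/D unit (C8, C9, C11–C16) that carries a bridgehead tertiary alcohol at C13 next to the exocyclic C16=C17. A γ-lactone (C19 on C4, oxygen on C10) bridges ring A 1,3-diaxially on the α-face, and ring B is trans-fused to ring A across C5–C10 and cis-fused to the six-membered ring C across C8–C9. There are nine stereocentres: C2, C3, C4, C5, C6 and C5, C10, C9, C8 form one contiguous array in which C4 and C8 are quaternary and C10 is fully substituted, while C13 is fixed by the bridge. The 3β-hydroxyl is β to the lactone carbonyl and can be epimerised by base through retro-aldol and aldol, the 13-hydroxy-16-ene unit rearranges in strong acid, and the neopentyl C7 carboxyl sits on an epimerisable C6. The real difficulty is ring B, which must be closed between the fully substituted C8 and C10 with the correct fusion to the lactone, together with the quaternary C4 beside it. The key step exploits the fact that C5 is β and C4 is α to the C19 lactone carbonyl while C6 is α to the C7 carboxyl: the C5–C6 bond is therefore a Michael bond onto a C19→C10 butenolide, and C4 emerges as an enolate that can be quaternised. A second feature specific to this gibberellin is the cis-2β,3β-diol, which is a pinacol retron across C2–C3.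

## Logic of the disconnections

24 ⇐ 23. Only the O–CH3 bond of the C7 ester is cut. The acid is carried as its methyl ester because the key step needs an ester enolate at C6. The forward step must cleave a hindered ester without generating the C3 alkoxide, which would open the retro-aldol path.

23 ⇐ 22. The C2–C3 bond is cut. The cis-diol is read as the pinacol of a dialdehyde, which removes ring A and two stereocentres and leaves both carbons at one oxidation level. The forward reductive coupling must give the cis-diol on the β-face; the α-face is occupied by the lactone bridge.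

22 ⇐ 21 ⇐ 20. No skeletal bond is cut. C3 is stepped back to a primary alcohol, C2 to a dioxolane and the C13 hydroxyl to a silyl ether, so that nothing enolisable or acidic other than C6–H is present when ring B is made.

20 ⇐ 17 (key). The C5–C6 bond of ring B and the C3–C4 bond are cut. This gives a planar butenolide carrying the C6 ester arm, plus a one-carbon electrophile; ring B and the stereocentres C4, C5 and C6 disappear. In one sentence: ring B is closed by intramolecular Michael addition of the C7 ester enolate to a C10-quaternary butenolide, and the lactone enolate so formed is hydroxymethylated at C4 in the same flask. The forward step needs 1,4-attack, cis-fusion of lactone and ring B, and trapping of the C4 enolate on the convex face.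

17 ⇐ 16. The C4=C5 double bond is cut by retro-metathesis to a methacrylate ester and a propenyl group on C10. The demand is ring closure to a trisubstituted butenolide at a tertiary centre without touching the 1,1-disubstituted C16=C17.

16 ⇐ 13 + 14. The C1–C10 bond and the O–C19 ester bond are cut, leaving a propenyl ketone at C10, a two-carbon acetal nucleophile and a methacryloyl unit. The demand is 1,2-addition with Felkin–Anh control by C9, which sets C10, and acylation of the new alkoxide before it can attack the C7 ester.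

13 ⇐ 12 ⇐ 11 ⇐ 10. No skeletal bond is cut. The C10 ketone is stepped back to a silyl-protected allylic alcohol and the C13 silyl ether to the free alcohol. C10 must stay at the alcohol level until C8 is quaternary, otherwise C9 would sit between two carbonyl groups and epimerise.

10 ⇐ 9. The C13–C16 bond is cut: ketyl addition to a propargyl group. This removes ring D, the bridgehead alcohol and the exocyclic methylene in one operation; the demand is 5-exo-dig closure from the conformer with the propargyl group axial.

9 ⇐ 8. The C8–C15 bond is cut: conjugate propargylation of a β,β-disubstituted enone. The quaternary C8 is lost; the forward addition must occur anti to the C9 substituent.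

8 ⇐ 6. The C6–C8 bond is cut: 1,2-addition of an acetate enolate to a vinylogous ester followed by hydrolytic carbonyl transposition. This returns ring C to a commercial 3-alkoxyenone.

6 ⇐ 5 ⇐ 4 ⇐ 1 + 2. The C9–C10 bond is cut as an aldol between the α′-enolate of 1 and 2. C9 becomes the first stereocentre; the forward sequence needs an anti-selective aldol and a kinetic resolution of the allylic alcohol.

## Other disconnections considered

Alternative 1: (the first that comes to mind) Cut C4–C5 and C2–C3 of ring A. The forward key step is an ester-tethered intramolecular Diels–Alder reaction of triene A1, in which a methacrylate on the C7 hydroxymethyl group adds to a C5=C10–C1=C2 diene on a complete B/C/D tricycle. This puts ring A last, so C6, C8, C9 and the whole bicyclooctane must first be built in a long linear sequence. The cycloaddition also delivers a C19→C7 lactone and a C1=C10 alkene. Both must then be corrected (lactone transposition to C10, alkene migration to C2=C3) before the diol can be introduced. The chosen plan makes the C19→C10 lactone directly and leaves C2 and C3 as aldehydes, ready for the diol.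

Alternative 2: Cut C4–C18 and the C10–O bond on an aromatic ring A. The forward key step is reductive methylation of hydrofluorene acid A2 at C4 under dissolving-metal conditions, followed by halolactonisation onto C10. Dissolving metal is not compatible with the allylic bridgehead alcohol and the exocyclic alkene, so rings C and D would have to come later. C5, C9 and C10 are set in separate, weakly controlled operations. The benzoic acid offers no handle for the 2β,3β-diol. The chosen key step sets C4, C5 and C6 together by ring constraint.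

Alternative 3: Cut C6–C8 as a 1,2-shift, copying the biosynthetic contraction of ring B. The forward key step is a photochemical Wolff ring contraction of diazoketone A3, a 20-nor-kauranolide in which C8 migrates from C7 to C6. The step sets only C6, and it sets it by ketene protonation. A3 already contains every other stereocentre and is no easier to make than the target. Natural kauranoids do not help, because they carry C20 and an unfunctionalised ring A. The chosen plan spends its key step on the congested C4/C5/C6 array instead.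

Key step: step 12

Remark: compound 4 is a racemate; its SMILES lists both enantiomers.
Remark: the sense of the kinetic resolution in step 2 follows the usual tartrate mnemonic for secondary (E)-allylic alcohols.

## Steps

Step 1
Reactants: 1 3-ethoxycyclohex-2-en-1-one; 2 (2E)-but-2-enal
Product: 4 rac-(6S*)-3-ethoxy-6-[(1S*,2E)-1-hydroxybut-2-en-1-yl]cyclohex-2-en-1-one (anti aldol), via boron dienolate 3 (not isolated)
Conditions: (c-C6H11)2BCl, Et3N, Et2O, −78 → 0 °C; then 2, −78 °C; MeOH, pH 7 buffer
Reagents that add atoms: none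
Why: Boron-mediated aldol addition at the α′-position of the vinylogous ester; the ring-locked E-enolate should react through a closed chair transition state to give the anti aldol, forming C9–C10 with 1,2-addition to the enal.

Step 2
Reactants: 4 rac-(6S*)-3-ethoxy-6-[(1S*,2E)-1-hydroxybut-2-en-1-yl]cyclohex-2-en-1-one
Product: 5 (6S)-3-ethoxy-6-[(1S,2E)-1-hydroxybut-2-en-1-yl]cyclohex-2-en-1-one
Conditions: Ti(Oi-Pr)4, L-(+)-diisopropyl tartrate, t-BuOOH (0.6 equiv), 4 Å MS, CH2Cl2, −20 °C
Reagents that add atoms: none
Why: Sharpless kinetic resolution of a secondary (E)-allylic alcohol; with the L-(+)-tartrate the (6R,1′R)-enantiomer should be epoxidised fast and the (6S,1′S)-alcohol recovered, which fixes C9 in the absolute sense needed.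

Step 3
Reactants: 5 (6S)-3-ethoxy-6-[(1S,2E)-1-hydroxybut-2-en-1-yl]cyclohex-2-en-1-one
Product: 6 (6S)-6-[(1S,2E)-1-{[tert-butyl(dimethyl)silyl]oxy}but-2-en-1-yl]-3-ethoxycyclohex-2-en-1-one
Conditions: TBSCl, imidazole, DMF, 25 °C
Reagents that add atoms: tert-butyl(chloro)dimethylsilane CC(C)(C)[Si](C)(C)Cl
Why: Standard silylation; the C10 oxygen must stay at the alcohol level and be masked until C8 is quaternary.

Step 4
Reactants: 6 (6S)-6-[(1S,2E)-1-{[tert-butyl(dimethyl)silyl]oxy}but-2-en-1-yl]-3-ethoxycyclohex-2-en-1-one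
Product: 8 methyl 2-[(6R)-6-[(1S,2E)-1-{[tert-butyl(dimethyl)silyl]oxy}but-2-en-1-yl]-3-oxocyclohex-1-en-1-yl]acetate, via lithium alkoxide adduct 7 (not isolated)
Conditions: MeOAc, LDA, THF, −78 °C; add 6; then 1 M HCl, THF, 0 °C
Reagents that add atoms: methyl acetate CC(=O)OC; water O
Why: Stork–Danheiser transposition: 1,2-addition of the acetate enolate to the vinylogous ester, then hydrolysis of the enol ether and dehydration, should give the conjugated enone with the C6–C7 arm on C8; C9 is untouched if the acid treatment is kept short and cold.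

Step 5
Reactants: 8 methyl 2-[(6R)-6-[(1S,2E)-1-{[tert-butyl(dimethyl)silyl]oxy}but-2-en-1-yl]-3-oxocyclohex-1-en-1-yl]acetate
Product: 9 methyl 2-[(1R,2R)-2-[(1S,2E)-1-{[tert-butyl(dimethyl)silyl]oxy}but-2-en-1-yl]-5-oxo-1-(prop-2-yn-1-yl)cyclohexyl]acetate
Conditions: allenyltributylstannane, TiCl4, CH2Cl2, −78 °C
Reagents that add atoms: allenyltributylstannane C=C=C[Sn](CCCC)(CCCC)CCCC
Why: Lewis-acid-promoted conjugate propargylation (Hosomi–Sakurai type, SE2′ at the allenylmetal) of a β,β-disubstituted enone; attack anti to the adjacent C9 substituent should set the quaternary C8 with C15 trans and the C6 arm cis to C10.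

Step 6
Reactants: 9 methyl 2-[(1R,2R)-2-[(1S,2E)-1-{[tert-butyl(dimethyl)silyl]oxy}but-2-en-1-yl]-5-oxo-1-(prop-2-yn-1-yl)cyclohexyl]acetate
Product: 10 methyl 2-[(1R,2R,5S)-2-[(1S,2E)-1-{[tert-butyl(dimethyl)silyl]oxy}but-2-en-1-yl]-5-hydroxy-6-methylidenebicyclo[3.2.1]octan-1-yl]acetate
Conditions: SmI2, HMPA, t-BuOH, THF, 0 °C
Reagents that add atoms: none
Why: Ketyl–alkyne reductive cyclisation (5-exo-dig) forms C13–C16 and gives the bridgehead alcohol and the exocyclic methylene at once; the configuration at C13 is dictated by the bridge, and ester and silyl ether are inert to SmI2.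

Step 7
Reactants: 10 methyl 2-[(1R,2R,5S)-2-[(1S,2E)-1-{[tert-butyl(dimethyl)silyl]oxy}but-2-en-1-yl]-5-hydroxy-6-methylidenebicyclo[3.2.1]octan-1-yl]acetate
Product: 11 methyl 2-[(1R,2R,5S)-5-hydroxy-2-[(1S,2E)-1-hydroxybut-2-en-1-yl]-6-methylidenebicyclo[3.2.1]octan-1-yl]acetate
Conditions: Bu4NF, AcOH (1:1), THF, 0 → 25 °C; used at once
Reagents that add atoms: none
Why: Fluoride desilylation of the secondary allylic silyl ether; acetic acid buffers the medium so that the freed C10 oxygen does not close a δ-lactone onto the C7 ester, and no other group is fluoride-labile.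

Step 8
Reactants: 11 methyl 2-[(1R,2R,5S)-5-hydroxy-2-[(1S,2E)-1-hydroxybut-2-en-1-yl]-6-methylidenebicyclo[3.2.1]octan-1-yl]acetate
Product: 12 methyl 2-[(1R,2R,5S)-2-[(2E)-but-2-enoyl]-5-hydroxy-6-methylidenebicyclo[3.2.1]octan-1-yl]acetate
Conditions: Dess–Martin periodinane, CH2Cl2, 25 °C
Reagents that add atoms: none
Why: Dess–Martin oxidation of the secondary allylic alcohol to the propenyl ketone; the tertiary C13 alcohol cannot be oxidised, and C9 is no longer flanked by a second carbonyl group.

Step 9
Reactants: 12 methyl 2-[(1R,2R,5S)-2-[(2E)-but-2-enoyl]-5-hydroxy-6-methylidenebicyclo[3.2.1]octan-1-yl]acetate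
Product: 13 methyl 2-[(1R,2R,5S)-2-[(2E)-but-2-enoyl]-6-methylidene-5-[(triethylsilyl)oxy]bicyclo[3.2.1]octan-1-yl]acetate
Conditions: Et3SiOTf, 2,6-lutidine, CH2Cl2, −78 °C
Reagents that add atoms: triethylsilyl trifluoromethanesulfonate CC[Si](CC)(CC)OS(=O)(=O)C(F)(F)F
Why: Silylation of the tertiary alcohol with a silyl triflate, so that only the C10 alkoxide is acylated in the next step and no acidic O–H is present in the key step.

Step 10
Reactants: 13 methyl 2-[(1R,2R,5S)-2-[(2E)-but-2-enoyl]-6-methylidene-5-[(triethylsilyl)oxy]bicyclo[3.2.1]octan-1-yl]acetate; 14 (1,3-dioxolan-2-ylmethyl)magnesium bromide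
Product: 16 (2S,3E)-1-(1,3-dioxolan-2-yl)-2-[(1R,2R,5S)-1-(2-methoxy-2-oxoethyl)-6-methylidene-5-[(triethylsilyl)oxy]bicyclo[3.2.1]octan-2-yl]pent-3-en-2-yl 2-methylprop-2-enoate, via bromomagnesium alkoxide 15 (not isolated)
Conditions: 14, CeCl3, THF, −78 °C; then methacryloyl chloride (excess), −78 → 0 °C
Reagents that add atoms: methacryloyl chloride CC(=C)C(=O)Cl
Why: Cerium-mediated 1,2-addition to the enone, then O-acylation of the alkoxide in the same flask; in the Felkin–Anh arrangement the nucleophile (C1) enters anti to the quaternary C8 with C11 on the carbonyl-oxygen side, which gives the C10 configuration of the target. The hindered C7 ester should not compete with the ketone at −78 °C, and the acid chloride is added cold and in excess so that acylation outruns attack of the alkoxide on the C7 ester.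

Step 11
Reactants: 16 (2S,3E)-1-(1,3-dioxolan-2-yl)-2-[(1R,2R,5S)-1-(2-methoxy-2-oxoethyl)-6-methylidene-5-[(triethylsilyl)oxy]bicyclo[3.2.1]octan-2-yl]pent-3-en-2-yl 2-methylprop-2-enoate
Product: 17 methyl 2-[(1R,2R,5S)-2-[(2S)-2-(1,3-dioxolan-2-ylmethyl)-4-methyl-5-oxo-2,5-dihydrofuran-2-yl]-6-methylidene-5-[(triethylsilyl)oxy]bicyclo[3.2.1]octan-1-yl]acetate
Conditions: second-generation Grubbs catalyst (10 mol%), toluene, 80 °C
Reagents that add atoms: none
Why: Ring-closing metathesis between the methacrylate and the propenyl group gives the α-methylbutenolide (C4=C5) and propene; the hindered 1,1-disubstituted C16=C17 has no partner at ring-forming distance.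

Step 12
Reactants: 17 methyl 2-[(1R,2R,5S)-2-[(2S)-2-(1,3-dioxolan-2-ylmethyl)-4-methyl-5-oxo-2,5-dihydrofuran-2-yl]-6-methylidene-5-[(triethylsilyl)oxy]bicyclo[3.2.1]octan-1-yl]acetate
Product: 20 methyl (4S,5R,6S,8S,9R,10R,13S)-2,2-(ethane-1,2-diyldioxy)-3-hydroxy-13-[(triethylsilyl)oxy]-2,3-seco-20-norgibberell-16-en-19,10-olid-7-oate, via lithium ester enolate 18 (not isolated), via lithium lactone enolate 19 (not isolated)
Conditions: LDA (1.2 equiv), THF, −78 → −30 °C; CH2O (gas), −78 °C; AcOH
Reagents that add atoms: formaldehyde C=O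
Why: LDA removes a proton from the only acidic C–H pair (C6–H2, α to the C7 ester) to give 18; C6 then adds to C5, the β-carbon of the butenolide, in a 5-(enolexo)-exo-trig Michael addition that closes ring B and gives lactone enolate 19, which monomeric formaldehyde hydroxymethylates at C4. The closest known reaction type is the intramolecular ester-enolate Michael addition to a butenolide with aldol trapping of the new enolate (Michael-initiated tandem reaction). C5 is set by the tether: through C8–C9, C6 can reach only the butenolide face that carries C9, so lactone and ring B become cis-fused and H5 ends cis to C1. C6 is set by the ester taking the exo side of the forming bicyclo[3.3.0] unit, trans to C4; this is also the stable arrangement and can be secured by equilibration. C4 is set by attack of formaldehyde on the convex face of the cis-fused lactone/ring-B bicycle, which places C3 cis to C1 and the methyl group endo. The step needs 1,4- rather than 1,2-attack on the lactone, which the five-membered transition state and the hindered enolate favour, and C- rather than O-trapping, for which a small reactive electrophile is chosen. Compound 17 has no other enolisable position because C10 is quaternary. Formaldehyde is introduced cold as soon as ring closure is complete, so that 19 is trapped before proton transfer from C6–H can move the enolate.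

Step 13
Reactants: 20 methyl (4S,5R,6S,8S,9R,10R,13S)-2,2-(ethane-1,2-diyldioxy)-3-hydroxy-13-[(triethylsilyl)oxy]-2,3-seco-20-norgibberell-16-en-19,10-olid-7-oate
Product: 21 methyl (4S,5R,6S,8S,9R,10R,13S)-3,13-dihydroxy-2-oxo-2,3-seco-20-norgibberell-16-en-19,10-olid-7-oate
Conditions: 1 M HCl, THF, 25 °C
Reagents that add atoms: water O
Why: Acid hydrolysis of the dioxolane and of the tertiary silyl ether; dilute acid at room temperature should stay below the threshold for rearrangement of the 13-hydroxy-16-ene unit, and C3 is kept as the alcohol so that the dialdehyde never meets acid.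

Step 14
Reactants: 21 methyl (4S,5R,6S,8S,9R,10R,13S)-3,13-dihydroxy-2-oxo-2,3-seco-20-norgibberell-16-en-19,10-olid-7-oate
Product: 22 methyl (4S,5R,6S,8S,9R,10R,13S)-13-hydroxy-2,3-dioxo-2,3-seco-20-norgibberell-16-en-19,10-olid-7-oate
Conditions: Dess–Martin periodinane, CH2Cl2, 0 °C; used at once
Reagents that add atoms: none
Why: Dess–Martin oxidation of the neopentyl primary alcohol under neutral conditions; the C3 aldehyde is not enolisable and the tertiary alcohol is inert.

Step 15
Reactants: 22 methyl (4S,5R,6S,8S,9R,10R,13S)-13-hydroxy-2,3-dioxo-2,3-seco-20-norgibberell-16-en-19,10-olid-7-oate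
Product: 23 methyl (2S,3R,4S,5R,6S,8S,9R,10R,13S)-2,3,13-trihydroxy-20-norgibberell-16-en-19,10-olid-7-oate (methyl ester of the target)
Conditions: SmI2 (3 equiv), t-BuOH, THF, −78 °C
Reagents that add atoms: none
Why: SmI2-mediated intramolecular pinacol coupling closes ring A through C2–C3; the samarium-bridged bis-ketyl should give the cis-diol, and the α-face is closed by the lactone bridge, so both hydroxyls should end β (2-equatorial, 3-axial). Lactone, ester and alkene are not reduced under these conditions.

Step 16
Reactants: 23 methyl (2S,3R,4S,5R,6S,8S,9R,10R,13S)-2,3,13-trihydroxy-20-norgibberell-16-en-19,10-olid-7-oate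
Product: 24 (2S,3R,4S,5R,6S,8S,9R,10R,13S)-2,3,13-trihydroxy-20-norgibberell-16-ene-7,19-dioic acid 19,10-lactone (the target)
Conditions: n-PrSLi, HMPA, 25 °C; then dilute HCl, 0 °C
Reagents that add atoms: none
Why: SN2 demethylation of the hindered ester by thiolate at the methyl carbon; the reagent is too weakly basic to form the C3 alkoxide, so retro-aldol epimerisation at C3 and epimerisation at C6 are avoided.

## Compound list

1 | 3-ethoxycyclohex-2-en-1-one | CCOC1=CC(=O)CCC1 | starting material
2 | (2E)-but-2-enal | C/C=C/C=O | starting material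
3 | dicyclohexylboron dienolate of 1, dicyclohexyl[(5-ethoxycyclohexa-1,5-dien-1-yl)oxy]borane | CCOC1=CC(OB(C2CCCCC2)C2CCCCC2)=CCC1 | intermediate
4 | rac-(6S*)-3-ethoxy-6-[(1S*,2E)-1-hydroxybut-2-en-1-yl]cyclohex-2-en-1-one (racemate, both enantiomers shown) | CCOC1=CC(=O)[C@@H](CC1)[C@@H](O)/C=C/C.CCOC1=CC(=O)[C@H](CC1)[C@H](O)/C=C/C | intermediate
5 | (6S)-3-ethoxy-6-[(1S,2E)-1-hydroxybut-2-en-1-yl]cyclohex-2-en-1-one | CCOC1=CC(=O)[C@@H](CC1)[C@@H](O)/C=C/C | intermediate
6 | (6S)-6-[(1S,2E)-1-{[tert-butyl(dimethyl)silyl]oxy}but-2-en-1-yl]-3-ethoxycyclohex-2-en-1-one | CCOC1=CC(=O)[C@@H](CC1)[C@@H](O[Si](C)(C)C(C)(C)C)/C=C/C | intermediate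
7 | lithium alkoxide of methyl 2-[(6S)-6-[(1S,2E)-1-{[tert-butyl(dimethyl)silyl]oxy}but-2-en-1-yl]-3-ethoxy-1-hydroxycyclohex-2-en-1-yl]acetate (both C1 epimers) | CCOC1=CC(O[Li])(CC(=O)OC)[C@@H](CC1)[C@@H](O[Si](C)(C)C(C)(C)C)/C=C/C | intermediate
8 | methyl 2-[(6R)-6-[(1S,2E)-1-{[tert-butyl(dimethyl)silyl]oxy}but-2-en-1-yl]-3-oxocyclohex-1-en-1-yl]acetate | COC(=O)CC1=CC(=O)CC[C@H]1[C@@H](O[Si](C)(C)C(C)(C)C)/C=C/C | intermediate
9 | methyl 2-[(1R,2R)-2-[(1S,2E)-1-{[tert-butyl(dimethyl)silyl]oxy}but-2-en-1-yl]-5-oxo-1-(prop-2-yn-1-yl)cyclohexyl]acetate | COC(=O)C[C@@]1(CC#C)CC(=O)CC[C@H]1[C@@H](O[Si](C)(C)C(C)(C)C)/C=C/C | intermediate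
10 | methyl 2-[(1R,2R,5S)-2-[(1S,2E)-1-{[tert-butyl(dimethyl)silyl]oxy}but-2-en-1-yl]-5-hydroxy-6-methylidenebicyclo[3.2.1]octan-1-yl]acetate | C=C1C[C@]2(CC(=O)OC)C[C@@]1(O)CC[C@H]2[C@@H](O[Si](C)(C)C(C)(C)C)/C=C/C | intermediate
11 | methyl 2-[(1R,2R,5S)-5-hydroxy-2-[(1S,2E)-1-hydroxybut-2-en-1-yl]-6-methylidenebicyclo[3.2.1]octan-1-yl]acetate | C=C1C[C@]2(CC(=O)OC)C[C@@]1(O)CC[C@H]2[C@@H](O)/C=C/C | intermediate
12 | methyl 2-[(1R,2R,5S)-2-[(2E)-but-2-enoyl]-5-hydroxy-6-methylidenebicyclo[3.2.1]octan-1-yl]acetate | C=C1C[C@]2(CC(=O)OC)C[C@@]1(O)CC[C@H]2C(=O)/C=C/C | intermediate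
13 | methyl 2-[(1R,2R,5S)-2-[(2E)-but-2-enoyl]-6-methylidene-5-[(triethylsilyl)oxy]bicyclo[3.2.1]octan-1-yl]acetate | C=C1C[C@]2(CC(=O)OC)C[C@@]1(O[Si](CC)(CC)CC)CC[C@H]2C(=O)/C=C/C | intermediate
14 | (1,3-dioxolan-2-ylmethyl)magnesium bromide | Br[Mg]CC1OCCO1 | starting material
15 | bromomagnesium alkoxide of the tertiary C10 carbinol formed from 13 and 14 | C=C1C[C@]2(CC(=O)OC)C[C@@]1(O[Si](CC)(CC)CC)CC[C@H]2[C@@](O[Mg]Br)(/C=C/C)CC1OCCO1 | intermediate
16 | (2S,3E)-1-(1,3-dioxolan-2-yl)-2-[(1R,2R,5S)-1-(2-methoxy-2-oxoethyl)-6-methylidene-5-[(triethylsilyl)oxy]bicyclo[3.2.1]octan-2-yl]pent-3-en-2-yl 2-methylprop-2-enoate | C=C1C[C@]2(CC(=O)OC)C[C@@]1(O[Si](CC)(CC)CC)CC[C@H]2[C@@](OC(=O)C(C)=C)(/C=C/C)CC1OCCO1 | intermediate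
17 | methyl 2-[(1R,2R,5S)-2-[(2S)-2-(1,3-dioxolan-2-ylmethyl)-4-methyl-5-oxo-2,5-dihydrofuran-2-yl]-6-methylidene-5-[(triethylsilyl)oxy]bicyclo[3.2.1]octan-1-yl]acetate | C=C1C[C@]2(CC(=O)OC)C[C@@]1(O[Si](CC)(CC)CC)CC[C@H]2[C@@]1(CC2OCCO2)OC(=O)C(C)=C1 | intermediate
18 | lithium enolate of the C7 ester of 17 (C6 carbanion equivalent; enolate geometry open) | C=C1C[C@]2(C=C(OC)O[Li])C[C@@]1(O[Si](CC)(CC)CC)CC[C@H]2[C@@]1(CC2OCCO2)OC(=O)C(C)=C1 | intermediate
19 | lithium enolate of the C19 lactone after closure of ring B (C4=C19 enolate) | C=C1C[C@]23C[C@@]1(O[Si](CC)(CC)CC)CC[C@H]2[C@@]1(CC2OCCO2)OC(O[Li])=C(C)[C@H]1[C@@H]3C(=O)OC | intermediate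
20 | methyl (4S,5R,6S,8S,9R,10R,13S)-2,2-(ethane-1,2-diyldioxy)-3-hydroxy-13-[(triethylsilyl)oxy]-2,3-seco-20-norgibberell-16-en-19,10-olid-7-oate (ring A open between C2 and C3) | C=C1C[C@]23C[C@@]1(O[Si](CC)(CC)CC)CC[C@H]2[C@@]1(CC2OCCO2)OC(=O)[C@](C)(CO)[C@H]1[C@@H]3C(=O)OC | intermediate
21 | methyl (4S,5R,6S,8S,9R,10R,13S)-3,13-dihydroxy-2-oxo-2,3-seco-20-norgibberell-16-en-19,10-olid-7-oate | C=C1C[C@]23C[C@@]1(O)CC[C@H]2[C@@]1(CC=O)OC(=O)[C@](C)(CO)[C@H]1[C@@H]3C(=O)OC | intermediate
22 | methyl (4S,5R,6S,8S,9R,10R,13S)-13-hydroxy-2,3-dioxo-2,3-seco-20-norgibberell-16-en-19,10-olid-7-oate | C=C1C[C@]23C[C@@]1(O)CC[C@H]2[C@@]1(CC=O)OC(=O)[C@](C)(C=O)[C@H]1[C@@H]3C(=O)OC | intermediate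
23 | methyl (2S,3R,4S,5R,6S,8S,9R,10R,13S)-2,3,13-trihydroxy-20-norgibberell-16-en-19,10-olid-7-oate (methyl ester of the target) | C=C1C[C@]23C[C@@]1(O)CC[C@H]2[C@@]12C[C@H](O)[C@H](O)[C@@](C)(C(=O)O1)[C@H]2[C@@H]3C(=O)OC | intermediate
24 | (2S,3R,4S,5R,6S,8S,9R,10R,13S)-2,3,13-trihydroxy-20-norgibberell-16-ene-7,19-dioic acid 19,10-lactone (the target gibberellin) | C=C1C[C@]23C[C@@]1(O)CC[C@H]2[C@@]12C[C@H](O)[C@H](O)[C@@](C)(C(=O)O1)[C@H]2[C@@H]3C(=O)O | target

## Step count and least certain steps

Total step count: 16. Longest linear sequence: 16 steps (from 1).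

**Step 12 (key step).** The most likely failure is attack of the ester enolate on the lactone carbonyl, or proton transfer in place of conjugate addition, because C5 lies between the substituted C4 and the quaternary C10. A second risk is hydroxymethylation from the concave face, or at C6 after proton transfer from C6–H to the lactone enolate.
The fallback closes ring B by a radical instead of an anion; it sets out from 17 and returns at 20. Enolate 18 is formed at −78 °C, where ring closure is slow, and is quenched at once with NBS to give the α-bromo ester F1. Bu3SnH and AIBN generate the C6 radical, which closes ring B by 5-exo-trig addition to C5 and is reduced at C4 to the saturated lactone F2 (both C4 epimers); the polarity of this addition is not ideal, but the five-membered ring closure should compensate. The lactone α-hydrogen of F2 is then the most accessible acidic site, and LDA followed by formaldehyde gives 20, the electrophile again entering on the convex face.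

**Step 10.** The β,β-dialkoxy Grignard reagent is sluggish. Enolisation at C9, conjugate addition and incomplete O-acylation of the crowded alkoxide may compete, the alkoxide may instead close a δ-lactone onto the C7 ester, and facial control at C10 rests on the Felkin–Anh preference alone.
The fallback brings C1–C2 in as an alkyne; it sets out from 13 and returns at 21. Lithium (trimethylsilyl)acetylide with CeCl3 adds 1,2 in the same Felkin sense, and methacryloyl chloride gives the enyne ester F3. Ring-closing metathesis gives the alkynyl butenolide F4. The Michael addition and hydroxymethylation of step 12 give the seco lactone F5. Bu4NF buffered with AcOH removes both silyl groups to give the terminal alkyne F6. Ruthenium-catalysed anti-Markovnikov hydration of the alkyne then gives aldehyde 21.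

**Step 11.** Metathesis may stall, because the catalyst must engage a propenyl group on a quaternary carbon and a 1,1-disubstituted acrylate; alkene isomerisation may then take over.
The fallback moves the methyl group out of the metathesis; it sets out from 13 and returns at 20. The alkoxide from 13 and 14 is acylated with acryloyl chloride to the acrylate F7, which closes more readily to the α-unsubstituted butenolide F8. Michael ring closure as in step 12 followed by methyl iodide gives the methyl lactone F9 (methyl on the convex face). A second deprotonation at C4 and formaldehyde then gives 20, because the second electrophile again enters on the convex face and pushes the methyl group to the endo position.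

**Step 15.** The dialdehyde may give the trans-diol (2β,3α, both equatorial). It may also be lost before coupling, by intramolecular aldol addition of C1 to C3 or by β-elimination of the C10 oxygen from the C2 aldehyde.
The fallback reaches the diol through the alkene; it sets out from 22 and returns at 23. Low-valent titanium (TiCl3, Zn–Cu, DME) couples the two aldehydes directly to the C2=C3 alkene, the ring-A 2-ene methyl ester F10. Osmium tetroxide then dihydroxylates the ring-A alkene on its open β-face to give 23. The 16-ene is hindered and 1,1-disubstituted, but it may compete, so OsO4 would be used in limiting amount.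

**Step 5.** The allylic silyl ether may ionise under TiCl4, the stannane may add 1,2, and the facial preference at the γ-substituted enone may be incomplete.
The fallback changes the ring-D precursor; it sets out from 8 and returns at 10. (2-Bromoallyl)trimethylsilane with a milder Lewis acid gives the 2-bromoallyl ketone F11 by Hosomi–Sakurai addition. Intramolecular Nozaki–Hiyama–Kishi addition of the vinyl bromide to the C13 ketone (CrCl2, NiCl2 catalyst) then gives 10 directly.

## Further compounds

F1 | step 12 | methyl 2-bromo-2-[(1S,2R,5S)-2-[(2S)-2-(1,3-dioxolan-2-ylmethyl)-4-methyl-5-oxo-2,5-dihydrofuran-2-yl]-6-methylidene-5-[(triethylsilyl)oxy]bicyclo[3.2.1]octan-1-yl]acetate (both C6 epimers) | C=C1C[C@]2(C(Br)C(=O)OC)C[C@@]1(O[Si](CC)(CC)CC)CC[C@H]2[C@@]1(CC2OCCO2)OC(=O)C(C)=C1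
F2 | step 12 | methyl (5S,6S,8S,9R,10S,13S)-2,2-(ethane-1,2-diyldioxy)-13-[(triethylsilyl)oxy]-3-nor-2,3-seco-20-norgibberell-16-en-19,10-olid-7-oate (C4 bears H and methyl, both C4 epimers) | C=C1C[C@]23C[C@@]1(O[Si](CC)(CC)CC)CC[C@H]2[C@@]1(CC2OCCO2)OC(=O)C(C)[C@H]1[C@@H]3C(=O)OC
F3 | step 10 | (4E)-3-[(1R,2R,5S)-1-(2-methoxy-2-oxoethyl)-6-methylidene-5-[(triethylsilyl)oxy]bicyclo[3.2.1]octan-2-yl]-1-(trimethylsilyl)hex-4-en-1-yn-3-yl 2-methylprop-2-enoate (C10 configured as in 16) | C=C1C[C@]2(CC(=O)OC)C[C@@]1(O[Si](CC)(CC)CC)CC[C@H]2[C@@](OC(=O)C(C)=C)(/C=C/C)C#C[Si](C)(C)C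
F4 | step 10 | methyl 2-[(1R,2R,5S)-2-{4-methyl-5-oxo-2-[(trimethylsilyl)ethynyl]-2,5-dihydrofuran-2-yl}-6-methylidene-5-[(triethylsilyl)oxy]bicyclo[3.2.1]octan-1-yl]acetate (C10 configured as in 17) | C=C1C[C@]2(CC(=O)OC)C[C@@]1(O[Si](CC)(CC)CC)CC[C@H]2[C@@]1(C#C[Si](C)(C)C)OC(=O)C(C)=C1
F5 | step 10 | analogue of 20 with a (trimethylsilyl)ethynyl group on C10 in place of the dioxolanylmethyl group | C=C1C[C@]23C[C@@]1(O[Si](CC)(CC)CC)CC[C@H]2[C@@]1(C#C[Si](C)(C)C)OC(=O)[C@](C)(CO)[C@H]1[C@@H]3C(=O)OC
F6 | step 10 | analogue of 21 with an ethynyl group on C10 in place of the 2-oxoethyl group | C=C1C[C@]23C[C@@]1(O)CC[C@H]2[C@@]1(C#C)OC(=O)[C@](C)(CO)[C@H]1[C@@H]3C(=O)OC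
F7 | step 11 | (2S,3E)-1-(1,3-dioxolan-2-yl)-2-[(1R,2R,5S)-1-(2-methoxy-2-oxoethyl)-6-methylidene-5-[(triethylsilyl)oxy]bicyclo[3.2.1]octan-2-yl]pent-3-en-2-yl prop-2-enoate | C=C1C[C@]2(CC(=O)OC)C[C@@]1(O[Si](CC)(CC)CC)CC[C@H]2[C@@](OC(=O)C=C)(/C=C/C)CC1OCCO1
F8 | step 11 | methyl 2-[(1R,2R,5S)-2-[(2S)-2-(1,3-dioxolan-2-ylmethyl)-5-oxo-2,5-dihydrofuran-2-yl]-6-methylidene-5-[(triethylsilyl)oxy]bicyclo[3.2.1]octan-1-yl]acetate | C=C1C[C@]2(CC(=O)OC)C[C@@]1(O[Si](CC)(CC)CC)CC[C@H]2[C@@]1(CC2OCCO2)OC(=O)C=C1
F9 | step 11 | analogue of 20 with hydrogen on C4 in place of the hydroxymethyl group, methyl on the convex face | C=C1C[C@]23C[C@@]1(O[Si](CC)(CC)CC)CC[C@H]2[C@@]1(CC2OCCO2)OC(=O)[C@H](C)[C@H]1[C@@H]3C(=O)OC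
F10 | step 15 | methyl 13-hydroxy-20-norgibberella-2,16-dien-19,10-olid-7-oate, the ring-A 2-ene corresponding to 23 (C4, C5, C6, C8, C9, C10 and C13 arranged as in 23) | C=C1C[C@]23C[C@@]1(O)CC[C@H]2[C@@]12CC=C[C@@](C)(C(=O)O1)[C@H]2[C@@H]3C(=O)OC
F11 | step 5 | methyl 2-[1-(2-bromoprop-2-en-1-yl)-2-[(1S,2E)-1-{[tert-butyl(dimethyl)silyl]oxy}but-2-en-1-yl]-5-oxocyclohexyl]acetate (ring stereocentres as in 9) | COC(=O)C[C@@]1(CC(Br)=C)CC(=O)CC[C@H]1[C@@H](O[Si](C)(C)C(C)(C)C)/C=C/C
A1 | alternative 1 | methacrylate of the 7-hydroxymethyl B/C/D tricycle carrying the C5=C10–C1=C2 diene | C=C1C[C@]23C[C@@]1(O)CC[C@H]2C(C=C)=C[C@@H]3COC(=O)C(C)=C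
A2 | alternative 2 | hydrofluorene with aromatic ring A, C4 carboxylic acid and C7 methyl ester | C=C1C[C@]23C[C@@]1(O)CC[C@H]2c1cccc(C(=O)O)c1[C@@H]3C(=O)OC
A3 | alternative 3 | 6-diazo-7-oxo-20-norkauranolide with a six-membered ring B | C=C1C[C@]23C[C@@]1(O)CC[C@H]2[C@@]12C[C@H](O)[C@H](O)[C@@](C)(C(=O)O1)[C@H]2C(=[N+]=[N-])C3=O
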